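**Retrosynthetic overview**

1. The target (isoflavone-type numbering: ring A C5–C8, pyranone O1/C2/C3/C4, ring B C1'–C6', furan O between C2 and C2') comes from its 5-O-methyl ether, which comes from a ring A β-keto ester and 2,2-dimethyl-2H-chromene-5,8-dione by Michael addition (C3–C1'), lactonisation (furan O–C2) and SNAr (O1–C8a).
2. The β-keto ester comes from 5-fluoro-7-methoxy-2,2-dimethyl-2H-chromene by two directed metalations (CO2 between F and OMe, prenyl between the two ether oxygens) and a two-carbon homologation.
3. That chromene comes, by desulfurisation and dehydrogenation, from a spiro-dithiane chromane made in the key step: lithiated 2-(2,6-difluoro-4-methoxyphenyl)-1,3-dithiane plus 2,2-dimethyloxirane joins the aldehyde-level pyran carbon C4'' to C3'' and then closes the pyran oxygen onto ring A C7 by SNAr.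
4. Enabling feature: ring A C8, which carries C4'', lies between two oxygen-bearing carbons, C7 (pyran O) and C8a (O1). Written as C–F they are equivalent, so the ring closure has no regiochemical choice and the second fluoride is kept as leaving group for the pyranone; C3''–C2''(Me)2–O is the intact skeleton of 2,2-dimethyloxirane.
5. Ring order: ring A pyran, then ring B pyran, ring B benzene (aromatisation) and its quinone, then the furan ring, then the pyranone ring.

Key step: step 2

Remark: the target has no stereocentre; the transient sp3 stereocentres of the selenide, the Michael adduct and the aroyl lactone are racemic and are drawn without configuration.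

**Route**

Step 1
Reactants: 1 2,6-difluoro-4-methoxybenzaldehyde; 2 propane-1,3-dithiol
Product: 3 2-(2,6-difluoro-4-methoxyphenyl)-1,3-dithiane
Conditions: BF3·OEt2 (0.2 equiv), CH2Cl2, 0 → 25 °C
Reagents that add atoms: none
Why: Lewis-acid-catalysed dithioacetalisation of an aromatic aldehyde, which masks the aldehyde and makes its carbon acidic for the polarity reversal of step 2.

Step 2
Reactants: 3 2-(2,6-difluoro-4-methoxyphenyl)-1,3-dithiane; 4 2,2-dimethyloxirane
Product: 6 5-fluoro-7-methoxy-2,2-dimethylspiro[chromane-4,2'-[1,3]dithiane], via lithium alkoxide 5 (not isolated)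
Conditions: n-BuLi, THF, −78 °C; 4, DMPU, −78 → 25 °C; then KOtBu, DMSO, 70 °C (one flask)
Reagents that add atoms: none
Why: Corey–Seebach umpolung: n-BuLi removes the dithiane C2–H (the former aldehyde carbon, future pyran C4'') and this acyl-anion equivalent opens 2,2-dimethyloxirane at its CH2 (future C3''), so two carbons that are both electrophilic in the parent aldehyde and epoxide are joined. The tertiary alkoxide 5 released by ring opening is six atoms from either ortho C–F carbon and, after exchange to potassium in DMSO, displaces fluoride by addition–elimination (SNAr, 6-exo-trig attack on the arene carbon through a Meisenheimer intermediate), which closes the pyran and makes the aryl–O bond. The closest known reaction types are epoxide openings by 2-aryl-2-lithio-1,3-dithianes and the base-mediated cyclisation of 3-(2-fluoroaryl)propanols to chromanes. No stereocentre is formed, since the spiro carbon carries two identical sulfur arms. The step needs opening at the epoxide CH2 (secured by the fully substituted other carbon), benzylic rather than ring metalation (the dithiane C–H is by far the more acidic, so proton transfer at −78 °C should funnel to it), and no choice between the fluorides (secured by the symmetry of the 2,6-difluoro-4-methoxyphenyl ring).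

Step 3
Reactants: 6 5-fluoro-7-methoxy-2,2-dimethylspiro[chromane-4,2'-[1,3]dithiane]
Product: 7 5-fluoro-7-methoxy-2,2-dimethylchromane
Conditions: Raney Ni (W-2), EtOH, reflux
Reagents that add atoms: none
Why: Mozingo desulfurisation should cleave both C–S bonds and leave CH2 at C4, with aryl fluoride and aryl ethers inert.

Step 4
Reactants: 7 5-fluoro-7-methoxy-2,2-dimethylchromane
Product: 8 5-fluoro-7-methoxy-2,2-dimethyl-2H-chromene
Conditions: DDQ, 1,4-dioxane, reflux
Reagents that add atoms: none
Why: DDQ dehydrogenation of a 2,2-dimethylchromane (hydride abstraction from benzylic C4, assisted by the ring oxygen and the 7-methoxy group, then loss of a C3 proton) should install the C3=C4 double bond.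

Step 5
Reactants: 8 5-fluoro-7-methoxy-2,2-dimethyl-2H-chromene
Product: 9 5-fluoro-7-methoxy-2,2-dimethyl-2H-chromene-6-carboxylic acid
Conditions: LiN(i-Pr)2 (LDA), THF, −78 °C; CO2 (gas), −78 → 0 °C; 1 M HCl
Reagents that add atoms: carbon dioxide, O=C=O
Why: Directed ortho-metalation and carboxylation: the amide base should remove only the C6 proton flanked by fluorine and methoxy (the C8–H between two ether oxygens is not acidic enough), and trapping at −78 °C precedes loss of LiF.

Step 6
Reactants: 9 5-fluoro-7-methoxy-2,2-dimethyl-2H-chromene-6-carboxylic acid; 10 1-bromo-3-methylbut-2-ene (prenyl bromide)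
Product: 11 5-fluoro-7-methoxy-2,2-dimethyl-8-(3-methylbut-2-en-1-yl)-2H-chromene-6-carboxylic acid
Conditions: s-BuLi (2.2 equiv), TMEDA, THF, −78 °C; CuBr·SMe2; 10, −78 → 0 °C; 1 M HCl
Reagents that add atoms: none
Why: Directed ortho-metalation of the lithium carboxylate at the only remaining ring C–H (C8, between OMe and the pyran oxygen), then copper-mediated allylation, which should take place at the primary carbon of prenyl bromide (SN2, not SN2') because the other terminus is fully substituted.

Step 7
Reactants: 11 5-fluoro-7-methoxy-2,2-dimethyl-8-(3-methylbut-2-en-1-yl)-2H-chromene-6-carboxylic acid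
Product: 13 methyl 3-[5-fluoro-7-methoxy-2,2-dimethyl-8-(3-methylbut-2-en-1-yl)-2H-chromen-6-yl]-3-oxopropanoate, via acyl imidazolide 12 (not isolated)
Conditions: CDI, THF, 25 → 50 °C; KO2CCH2CO2Me, MgCl2, Et3N, MeCN, 25 → 60 °C; 1 M HCl
Reagents that add atoms: potassium methyl malonate, [K+].[O-]C(=O)CC(=O)OC
Why: Masamune–Brooks homologation: the acyl imidazolide C-acylates the magnesium enolate of the malonate half-ester and decarboxylation on work-up gives the β-keto ester under conditions that should spare the prenyl and chromene double bonds.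

Step 8
Reactants: 14 cyclohexane-1,3-dione; 15 3-methylbut-2-enal
Product: 17 2,2-dimethyl-2,6,7,8-tetrahydro-5H-chromen-5-one, via alkylidene dione 16 (not isolated)
Conditions: ethylenediammonium diacetate (10 mol%), MeOH, 25 °C
Reagents that add atoms: none
Why: Knoevenagel condensation followed by oxa-6π electrocyclisation of the 1-oxatriene (formal [3+3] pyran annulation of a 1,3-dione with an enal).

Step 9
Reactants: 17 2,2-dimethyl-2,6,7,8-tetrahydro-5H-chromen-5-one
Product: 19 2,2-dimethyl-2H-chromen-5-ol, via selenide 18 (not isolated)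
Conditions: LiN(i-Pr)2 (LDA), THF, −78 °C; PhSeCl; then 30% H2O2, pyridine, CH2Cl2, 0 → 25 °C
Reagents that add atoms: none
Why: Selenenylation of the kinetic α'-enolate and selenoxide syn-elimination give a cross-conjugated dienone that should tautomerise to the phenol (aromatisation of ring B).

Step 10
Reactants: 19 2,2-dimethyl-2H-chromen-5-ol
Product: 20 2,2-dimethyl-2H-chromene-5,8-dione
Conditions: K2[ON(SO3)2] (Fremy's salt, 2.2 equiv), KH2PO4 (aq.), acetone, 0 → 25 °C
Reagents that add atoms: potassium nitrosodisulfonate, [K+].[K+].[O]N(S(=O)(=O)[O-])S(=O)(=O)[O-]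
Why: Teuber oxidation of a phenol with a free para position should give the para-quinone and leave the chromene double bond untouched.

Step 11
Reactants: 13 methyl 3-[5-fluoro-7-methoxy-2,2-dimethyl-8-(3-methylbut-2-en-1-yl)-2H-chromen-6-yl]-3-oxopropanoate; 20 2,2-dimethyl-2H-chromene-5,8-dione
Product: 23 5-O-methyl ether of the target (5-methoxy in place of 5-hydroxy on ring A), via hydroquinone adduct 21 (not isolated), via aroyl lactone 22 (not isolated)
Conditions: Et3N (0.2 equiv), CH2Cl2, −20 → 0 °C, N2; then K2CO3, degassed DMF, 80 °C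
Reagents that add atoms: none
Why: Michael addition of the β-keto ester to the quinone at C6 (the CH para to the ring-oxygen-bearing carbon and β to the carbonyl that is not deactivated as a vinylogous ester, as in Nenitzescu-type additions to alkoxyquinones) and tautomerisation give hydroquinone 21, whose 5-phenoxide lactonises onto the ester under carbonate, after which the enolate oxygen of the 3-aroylbenzofuran-2(3H)-one 22 displaces the ortho fluoride (SNAr activated by the ortho ketone) and closes the pyranone.

Step 12
Reactants: 23 5-O-methyl ether of the target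
Product: 24 target
Conditions: MgI2·OEt2, THF, 60 °C; 1 M HCl
Reagents that add atoms: none
Why: Chelation-controlled demethylation: magnesium binds the C4 carbonyl and the peri 5-methoxy oxygen and iodide removes the methyl group, a mild method that should avoid acid-induced cyclisation of the 6-prenyl group onto the freed 5-OH.

**Compound list**

1 | 2,6-difluoro-4-methoxybenzaldehyde | COc1cc(F)c(C=O)c(F)c1 | starting material
2 | propane-1,3-dithiol | SCCCS | starting material
3 | 2-(2,6-difluoro-4-methoxyphenyl)-1,3-dithiane | COc1cc(F)c(C2SCCCS2)c(F)c1 | intermediate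
4 | 2,2-dimethyloxirane | CC1(C)CO1 | starting material
5 | lithium 1-[2-(2,6-difluoro-4-methoxyphenyl)-1,3-dithian-2-yl]-2-methylpropan-2-olate | [Li]OC(C)(C)CC1(SCCCS1)c1c(F)cc(OC)cc1F | intermediate
6 | 5-fluoro-7-methoxy-2,2-dimethylspiro[chromane-4,2'-[1,3]dithiane] | COc1cc(F)c2c(c1)OC(C)(C)CC21SCCCS1 | intermediate
7 | 5-fluoro-7-methoxy-2,2-dimethylchromane | COc1cc(F)c2CCC(C)(C)Oc2c1 | intermediate
8 | 5-fluoro-7-methoxy-2,2-dimethyl-2H-chromene | COc1cc(F)c2C=CC(C)(C)Oc2c1 | intermediate
9 | 5-fluoro-7-methoxy-2,2-dimethyl-2H-chromene-6-carboxylic acid | COc1cc2OC(C)(C)C=Cc2c(F)c1C(O)=O | intermediate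
10 | 1-bromo-3-methylbut-2-ene (prenyl bromide) | CC(C)=CCBr | starting material
11 | 5-fluoro-7-methoxy-2,2-dimethyl-8-(3-methylbut-2-en-1-yl)-2H-chromene-6-carboxylic acid | COc1c(CC=C(C)C)c2OC(C)(C)C=Cc2c(F)c1C(O)=O | intermediate
12 | [5-fluoro-7-methoxy-2,2-dimethyl-8-(3-methylbut-2-en-1-yl)-2H-chromen-6-yl](1H-imidazol-1-yl)methanone | COc1c(CC=C(C)C)c2OC(C)(C)C=Cc2c(F)c1C(=O)n1ccnc1 | intermediate
13 | methyl 3-[5-fluoro-7-methoxy-2,2-dimethyl-8-(3-methylbut-2-en-1-yl)-2H-chromen-6-yl]-3-oxopropanoate | COC(=O)CC(=O)c1c(F)c2C=CC(C)(C)Oc2c(CC=C(C)C)c1OC | intermediate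
14 | cyclohexane-1,3-dione | O=C1CCCC(=O)C1 | starting material
15 | 3-methylbut-2-enal | CC(C)=CC=O | starting material
16 | 2-(3-methylbut-2-en-1-ylidene)cyclohexane-1,3-dione | CC(C)=CC=C1C(=O)CCCC1=O | intermediate
17 | 2,2-dimethyl-2,6,7,8-tetrahydro-5H-chromen-5-one | CC1(C)C=CC2=C(O1)CCCC2=O | intermediate
18 | 2,2-dimethyl-6-(phenylselanyl)-2,6,7,8-tetrahydro-5H-chromen-5-one (racemic) | CC1(C)C=CC2=C(O1)CCC([Se]c1ccccc1)C2=O | intermediate
19 | 2,2-dimethyl-2H-chromen-5-ol | CC1(C)C=Cc2c(O)cccc2O1 | intermediate
20 | 2,2-dimethyl-2H-chromene-5,8-dione | CC1(C)C=CC2=C(O1)C(=O)C=CC2=O | intermediate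
21 | methyl 2-(5,8-dihydroxy-2,2-dimethyl-2H-chromen-6-yl)-3-[5-fluoro-7-methoxy-2,2-dimethyl-8-(3-methylbut-2-en-1-yl)-2H-chromen-6-yl]-3-oxopropanoate (racemic) | COC(=O)C(C(=O)c1c(F)c2C=CC(C)(C)Oc2c(CC=C(C)C)c1OC)c1cc(O)c2OC(C)(C)C=Cc2c1O | intermediate
22 | 3-aroylbenzofuran-2(3H)-one from 21 by lactonisation onto the 5-OH of the dihydroxychromene (free 8-OH; racemic at C3 and enolisable) | O=C1Oc2c3C=CC(C)(C)Oc3c(O)cc2C1C(=O)c1c(F)c2C=CC(C)(C)Oc2c(CC=C(C)C)c1OC | intermediate
23 | 5-O-methyl ether of the target: 5'-hydroxy-5-methoxy-6-(3-methylbut-2-en-1-yl)benzofuro[2,3-b]chromen-11-one core with 2,2-dimethyl-2H-pyran rings fused at C7(O)/C8(C) and C4'(O)/C3'(C) | CC(C)=CCc1c2c(c3oc4oc5c6c(c(O)cc5c4c(=O)c3c1OC)OC(C)(C)C=C6)C=CC(C)(C)O2 | intermediate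
24 | target: 5,5'-dihydroxy-6-(3-methylbut-2-en-1-yl) coumaronochromone (benzofuro[2,3-b]chromen-11-one) with 2,2-dimethyl-2H-pyran rings fused at C7(O)/C8(C) of ring A and C4'(O)/C3'(C) of ring B | CC(C)=CCc1c2c(c3oc4oc5c6c(c(O)cc5c4c(=O)c3c1O)OC(C)(C)C=C6)C=CC(C)(C)O2 | target

**Summary**

Total step count: 12. Longest linear sequence: 9 steps (steps 1–7, 11, 12); the ring B quinone (steps 8–10) joins at step 11.

Steps most likely to fail:

1. Step 11. The hydroquinone adduct may be re-oxidised by unreacted quinone (redox exchange), the quinone may decompose under base, or the adduct may close onto the ketone instead of the ester (benzofuran formation). Fallback, setting out from 20 and 11 and returning at 23: the furanone is built before the fragments meet. Mukaiyama–Michael addition of 1-(tert-butyldimethylsilyloxy)-1-methoxyethene to 20, followed by dilute HCl in THF, should give the hydroxy lactone F1. TBSCl and imidazole in DMF should give its silyl ether F2. Acid 11 is converted with oxalyl chloride and catalytic DMF into the acid chloride F3. C-acylation of the lithium enolate of F2 (LiN(SiMe3)2, THF, −78 °C, with DMAP to rearrange any O-acyl isomer) with F3 should give the silylated aroyl lactone F4. K2CO3 in DMF at 80 °C then closes the pyranone by SNAr, and the fluoride released removes the silyl group, giving 23.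

2. Step 2. Opening of the epoxide by the hindered, doubly ortho-substituted dithiane anion may be slow, ring metalation next to fluorine with loss of LiF may compete, and the SNAr may stop short of completion. Fallback, setting out from 1 and returning at 7: Horner–Wadsworth–Emmons reaction of 1 with triethyl phosphonoacetate and NaH should give ethyl (E)-3-(2,6-difluoro-4-methoxyphenyl)prop-2-enoate F5. Hydrogenation over Pd/C should give ethyl 3-(2,6-difluoro-4-methoxyphenyl)propanoate F6. Excess MeMgBr should give 4-(2,6-difluoro-4-methoxyphenyl)-2-methylbutan-2-ol F7. NaH in DMF at 100 °C then closes the chromane 7 by intramolecular SNAr.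

3. Step 6. s-BuLi may add to the carboxylate, the dianion may be poorly soluble and metalate incompletely, and the carboxylate may be O-alkylated. Fallback, setting out from 8 and returning at 11 (it replaces steps 5 and 6): the acidic C6 position is blocked first. LiN(i-Pr)2 then Me3SiCl should give (5-fluoro-7-methoxy-2,2-dimethyl-2H-chromen-6-yl)trimethylsilane F8. n-BuLi/TMEDA metalation at C8, CuBr·SMe2 and prenyl bromide 10 should give the 8-prenyl silane F9. Bu4NF in wet THF should remove the silyl group to give 5-fluoro-7-methoxy-2,2-dimethyl-8-(3-methylbut-2-en-1-yl)-2H-chromene F10. Metalation with LiN(i-Pr)2 and carboxylation as in step 5 then gives 11.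

Further compounds
F1 | step 11 | hydroxy lactone: benzofuran-2(3H)-one from (5,8-dihydroxy-2,2-dimethyl-2H-chromen-6-yl)acetic acid closed on the 5-OH (free 8-OH) | O=C1Cc2cc(O)c3OC(C)(C)C=Cc3c2O1
F2 | step 11 | tert-butyldimethylsilyl ether of F1 | O=C1Cc2cc(O[Si](C)(C)C(C)(C)C)c3OC(C)(C)C=Cc3c2O1
F3 | step 11 | 5-fluoro-7-methoxy-2,2-dimethyl-8-(3-methylbut-2-en-1-yl)-2H-chromene-6-carbonyl chloride | COc1c(CC=C(C)C)c2OC(C)(C)C=Cc2c(F)c1C(Cl)=O
F4 | step 11 | silyl ether of aroyl lactone 22 (racemic at C3) | O=C1Oc2c3C=CC(C)(C)Oc3c(O[Si](C)(C)C(C)(C)C)cc2C1C(=O)c1c(F)c2C=CC(C)(C)Oc2c(CC=C(C)C)c1OC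
F5 | step 2 | ethyl (E)-3-(2,6-difluoro-4-methoxyphenyl)prop-2-enoate | COc1cc(F)c(/C=C/C(=O)OCC)c(F)c1
F6 | step 2 | ethyl 3-(2,6-difluoro-4-methoxyphenyl)propanoate | COc1cc(F)c(CCC(=O)OCC)c(F)c1
F7 | step 2 | 4-(2,6-difluoro-4-methoxyphenyl)-2-methylbutan-2-ol | COc1cc(F)c(CCC(C)(C)O)c(F)c1
F8 | step 6 | (5-fluoro-7-methoxy-2,2-dimethyl-2H-chromen-6-yl)trimethylsilane | COc1cc2OC(C)(C)C=Cc2c(F)c1[Si](C)(C)C
F9 | step 6 | [5-fluoro-7-methoxy-2,2-dimethyl-8-(3-methylbut-2-en-1-yl)-2H-chromen-6-yl]trimethylsilane | COc1c(CC=C(C)C)c2OC(C)(C)C=Cc2c(F)c1[Si](C)(C)C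
F10 | step 6 | 5-fluoro-7-methoxy-2,2-dimethyl-8-(3-methylbut-2-en-1-yl)-2H-chromene | COc1cc(F)c2C=CC(C)(C)Oc2c1CC=C(C)C
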